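## Retrosynthetic overview

1. The only ring, the 14-membered lactone, is closed late by Shiina macrolactonisation (C1 acyl to O13) of a seco acid; the C3 ketone is unmasked afterwards by oxidation, then the protecting groups are removed.
2. The C12–C13 bond, the 13S centre and the 11E diene come from a new enantioselective nickel-catalysed reductive coupling of a 1,3-enyne with propanal.
3. C1–C3 is added by an Evans syn-aldol on the C3 aldehyde (sets C2); C10–C11 by Sonogashira coupling of an enol triflate with a silyl propargyl ether.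
4. C7–C8 and the 8S centre come from a rhodium/BINAP conjugate addition of an alkenylboronate to pent-3-en-2-one; the 6E alkene from zirconium-catalysed carboalumination.
5. The 4R centre comes from Sharpless epoxidation of mono-PMB 2-methylidenepropane-1,3-diol, with acetylide opening of the epoxide forming C5–C6.

Assumption: positions are numbered C1 (lactone carbonyl) to C13 (carbinol carbon), C4' and C12' being the hydroxymethyl carbons, the target being (2R,4R,6E,8S,11E,13S); the route is written for the enantiomer of the proposed nickel ligand that gives 13S (to be fixed on a model enyne).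

## Route

Step 1
Reactants: 1 2-methylidenepropane-1,3-diol
Product: 2 mono-PMB ether 2-{[(4-methoxyphenyl)methoxy]methyl}prop-2-en-1-ol
Conditions: NaH (1.0 equiv), 4-methoxybenzyl chloride (1.0 equiv), Bu4NI (cat.), THF/DMF, 0 °C to rt, diol 1 in threefold excess
Reagents that add atoms: 4-methoxybenzyl chloride COc1ccc(CCl)cc1
Why: Williamson etherification of the monoalkoxide of a symmetric diol used in excess gives the mono-ether and makes the two CH2O arms different for the desymmetrising epoxidation.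

Step 2
Reactants: 2 mono-PMB ether
Product: 3 epoxy alcohol [(2S)-2-{[(4-methoxyphenyl)methoxy]methyl}oxiran-2-yl]methanol
Conditions: Ti(OiPr)4 (10 mol%), L-(+)-diethyl tartrate (12 mol%), t-BuOOH (2 equiv), 4 Å molecular sieves, CH2Cl2, −20 °C
Reagents that add atoms: tert-butyl hydroperoxide CC(C)(C)OO
Why: Sharpless asymmetric epoxidation; the L-(+)-tartrate titanium complex delivers oxygen to the alkene face that gives the 2S epoxide (the same face as in (S)-glycidol formation), which fixes the future C4 centre.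

Step 3
Reactants: 3 epoxy alcohol
Product: 4 alkyne diol (2R)-2-{[(4-methoxyphenyl)methoxy]methyl}pent-4-yne-1,2-diol
Conditions: LiC≡CH·H2NCH2CH2NH2 (4 equiv), DMSO, rt; H2O quench
Reagents that add atoms: lithium acetylide–ethylenediamine complex [Li]C#C.NCCN
Why: SN2 opening of the 2,2-disubstituted epoxide at its CH2 terminus by acetylide forms C5–C6 without touching the quaternary centre, and a Payne shift of the alkoxide is degenerate here and leads to the same enantiomer.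

Step 4
Reactants: 4 alkyne diol
Product: 5 alkyne acetonide (4S)-4-{[(4-methoxyphenyl)methoxy]methyl}-2,2-dimethyl-4-(prop-2-yn-1-yl)-1,3-dioxolane
Conditions: Me2C(OMe)2, PPTS (5 mol%), CH2Cl2, rt
Reagents that add atoms: 2,2-dimethoxypropane COC(C)(C)OC
Why: acid-catalysed transketalisation ties the tertiary C4 hydroxyl and the free CH2OH arm (C4') into a dioxolane and leaves the PMB-bearing arm distinct as the future C3.

Step 5
Reactants: 5 alkyne acetonide
Product: 7 alkenyl iodide (4S)-4-[(2E)-3-iodo-2-methylprop-2-en-1-yl]-4-{[(4-methoxyphenyl)methoxy]methyl}-2,2-dimethyl-1,3-dioxolane, via alkenyl(dimethyl)alane 6 (not isolated)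
Conditions: AlMe3 (3 equiv), Cp2ZrCl2 (25 mol%), CH2Cl2, 0 °C to rt; then I2, THF, −30 to 0 °C
Reagents that add atoms: trimethylaluminium C[Al](C)C; iodine II
Why: Negishi zirconium-catalysed carboalumination adds methyl and aluminium syn across the terminal alkyne (methyl to the internal carbon) and iodinolysis with retention gives the E trisubstituted alkenyl iodide, which fixes the C6=C7 geometry.

Step 6
Reactants: 7 alkenyl iodide
Product: 8 alkenylboronate 2-[(1E)-3-{(4S)-4-{[(4-methoxyphenyl)methoxy]methyl}-2,2-dimethyl-1,3-dioxolan-4-yl}-2-methylprop-1-en-1-yl]-4,4,5,5-tetramethyl-1,3,2-dioxaborolane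
Conditions: bis(pinacolato)diboron (1.2 equiv), PdCl2(PPh3)2 (3 mol%), PPh3 (6 mol%), KOPh (1.5 equiv), toluene, 50 °C
Reagents that add atoms: bis(pinacolato)diboron CC1(C)OB(OC1(C)C)B1OC(C)(C)C(C)(C)O1
Why: Miyaura borylation of an alkenyl iodide proceeds with retention of the double-bond geometry and tolerates the acetal and ether groups.

Step 7
Reactants: 8 alkenylboronate; 9 (3E)-pent-3-en-2-one
Product: 10 methyl ketone (4S,5E)-7-[(4S)-4-{[(4-methoxyphenyl)methoxy]methyl}-2,2-dimethyl-1,3-dioxolan-4-yl]-4,6-dimethylhept-5-en-2-one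
Conditions: [RhCl(cod)]2 (2.5 mol%), (R)-BINAP (6 mol%), KOH (0.3 equiv), 9 (3 equiv), dioxane/H2O (10:1), 50 °C
Reagents that add atoms: none
Why: Hayashi–Miyaura rhodium-catalysed asymmetric conjugate addition forms C7–C8; by the carbonyl-side recognition model the (S)-ligand exposes the α-si face of the enone, so (R)-BINAP delivers the alkenyl group from the α-re face and sets the 8S methyl centre under catalyst control with the alkene geometry kept.

Step 8
Reactants: 10 methyl ketone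
Product: 12 enol triflate (4S,5E)-7-[(4S)-4-{[(4-methoxyphenyl)methoxy]methyl}-2,2-dimethyl-1,3-dioxolan-4-yl]-4,6-dimethylhepta-1,5-dien-2-yl trifluoromethanesulfonate, via lithium enolate 11 (not isolated)
Conditions: LiN(iPr)2 (1.1 equiv), THF, −78 °C; then PhNTf2 (1.2 equiv), −78 to 0 °C
Reagents that add atoms: N-phenylbis(trifluoromethanesulfonimide) O=S(=O)(N(c1ccccc1)S(=O)(=O)C(F)(F)F)C(F)(F)F
Why: kinetic deprotonation of the methyl ketone at the unhindered CH3 and O-triflation of the terminal enolate give the 2-triflyloxy-1-alkene whose CH2 becomes the exocyclic C10 methylidene.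

Step 9
Reactants: 12 enol triflate; 13 tert-butyl(diphenyl)(prop-2-yn-1-yloxy)silane
Product: 14 enyne PMB ether (4S)-4-[(2E,4S)-9-{[tert-butyl(diphenyl)silyl]oxy}-2,4-dimethyl-6-methylidenenon-2-en-7-yn-1-yl]-4-{[(4-methoxyphenyl)methoxy]methyl}-2,2-dimethyl-1,3-dioxolane
Conditions: Pd(PPh3)4 (5 mol%), CuI (10 mol%), iPr2NH (3 equiv), THF, rt
Reagents that add atoms: none
Why: Sonogashira coupling of the alkenyl triflate with the terminal alkyne forms C10–C11 and gives the 2-substituted 1,3-enyne.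

Step 10
Reactants: 14 enyne PMB ether
Product: 15 enyne alcohol {(4S)-4-[(2E,4S)-9-{[tert-butyl(diphenyl)silyl]oxy}-2,4-dimethyl-6-methylidenenon-2-en-7-yn-1-yl]-2,2-dimethyl-1,3-dioxolan-4-yl}methanol
Conditions: DDQ (1.3 equiv), CH2Cl2/pH 7 buffer (10:1), 0 °C
Reagents that add atoms: none
Why: oxidative PMB cleavage by DDQ is done at the enyne stage, before the oxidation-sensitive dienyl carbinol exists, and leaves the acetonide and the silyl ether alone.

Step 11
Reactants: 15 enyne alcohol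
Product: 16 enyne aldehyde (4R)-4-[(2E,4S)-9-{[tert-butyl(diphenyl)silyl]oxy}-2,4-dimethyl-6-methylidenenon-2-en-7-yn-1-yl]-2,2-dimethyl-1,3-dioxolane-4-carbaldehyde
Conditions: Dess–Martin periodinane (1.3 equiv), CH2Cl2, 0 °C to rt
Reagents that add atoms: none
Why: Dess–Martin oxidation of the neopentyl primary alcohol gives the C3 aldehyde, which has no α-hydrogen and cannot epimerise.

Step 12
Reactants: 16 enyne aldehyde; 17 (4R)-4-benzyl-3-propanoyl-1,3-oxazolidin-2-one
Product: 19 aldol adduct (4R)-4-benzyl-3-[(2R,3R)-3-{(4R)-4-[(2E,4S)-9-{[tert-butyl(diphenyl)silyl]oxy}-2,4-dimethyl-6-methylidenenon-2-en-7-yn-1-yl]-2,2-dimethyl-1,3-dioxolan-4-yl}-3-hydroxy-2-methylpropanoyl]-1,3-oxazolidin-2-one, via dibutylboron Z-enolate 18 (not isolated)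
Conditions: 17 (1.3 equiv), Bu2BOTf (1.4 equiv), iPr2NEt (1.6 equiv), CH2Cl2, −78 to 0 °C; then 16, −78 to 0 °C; then pH 7 buffer, MeOH, 30% H2O2, 0 °C
Reagents that add atoms: none
Why: Evans syn-aldol reaction, in which the Z boron enolate of the (R)-benzyl oxazolidinone reacts through a Zimmerman–Traxler chair on the enolate face opposite the benzyl group and sets C2 as R (and C3 as R, later oxidised) under auxiliary control.

Step 13
Reactants: 19 aldol adduct
Product: 20 silyl ether (4R)-4-benzyl-3-[(2R,3R)-3-{(4R)-4-[(2E,4S)-9-{[tert-butyl(diphenyl)silyl]oxy}-2,4-dimethyl-6-methylidenenon-2-en-7-yn-1-yl]-2,2-dimethyl-1,3-dioxolan-4-yl}-2-methyl-3-[(triethylsilyl)oxy]propanoyl]-1,3-oxazolidin-2-one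
Conditions: Et3SiOTf (1.5 equiv), 2,6-lutidine (2.5 equiv), CH2Cl2, −78 to 0 °C
Reagents that add atoms: triethylsilyl trifluoromethanesulfonate CC[Si](CC)(CC)OS(=O)(=O)C(F)(F)F
Why: silylation of the hindered C3 carbinol with the silyl triflate blocks retro-aldol and β-lactone pathways and gives an ether that can later be removed in the presence of the tert-butyldiphenylsilyl group.

Step 14
Reactants: 20 silyl ether; 21 propanal
Product: 22 dienyl alcohol (4R)-4-benzyl-3-[(2R,3R)-3-{(4R)-4-[(2E,4S,7E,9S)-8-({[tert-butyl(diphenyl)silyl]oxy}methyl)-9-hydroxy-2,4-dimethyl-6-methylideneundeca-2,7-dien-1-yl]-2,2-dimethyl-1,3-dioxolan-4-yl}-2-methyl-3-[(triethylsilyl)oxy]propanoyl]-1,3-oxazolidin-2-one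
Conditions: Ni(cod)2 (10 mol%), proposed ligand trans-1-cyclopentyl-2,5-diphenylphospholane (20 mol%, enantiomer giving the 13S product; ligand stereocentres left unspecified in the SMILES: C1CCC(C1)P1C(CCC1c1ccccc1)c1ccccc1), Et3B (2.5 equiv), 21 (3 equiv), EtOAc, 0 °C to rt; aq. NaHCO3
Reagents that add atoms: none
Why: Proposed new method: a ligand-controlled enantioselective nickel-catalysed reductive coupling of a 2-alkyl-1,3-enyne with an unbranched aliphatic aldehyde, in which zerovalent nickel carrying one monophosphine and bound to the enyne undergoes oxidative cyclisation with propanal at the alkyne carbon remote from the alkene (C12), the C2-symmetric 2,5-diphenylphospholane (a chiral analogue of the tricyclopentylphosphine that is best in the achiral reaction) forcing the ethyl group of the aldehyde away from a phenyl wall so that one aldehyde face reacts and C13 is set as S, after which ethyl transfer from Et3B, β-hydride elimination and C–H reductive elimination place hydrogen syn to the new bond and give the 11E diene; the closest known reaction is the nickel/Et3B reductive coupling of 1,3-enynes with aldehydes using achiral phosphines, for which chiral monophosphines have so far given only modest selectivity.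

Step 15
Reactants: 22 dienyl alcohol
Product: 24 seco acid (2R,3R)-3-{(4R)-4-[(2E,4S,7E,9S)-8-({[tert-butyl(diphenyl)silyl]oxy}methyl)-9-hydroxy-2,4-dimethyl-6-methylideneundeca-2,7-dien-1-yl]-2,2-dimethyl-1,3-dioxolan-4-yl}-2-methyl-3-[(triethylsilyl)oxy]propanoic acid, via lithium peroxycarboxylate 23 (not isolated)
Conditions: LiOH (2 equiv), 30% H2O2 (5 equiv), THF/H2O (3:1), 0 °C; then aq. Na2SO3; then 0.5 M HCl to pH 4
Reagents that add atoms: hydrogen peroxide OO
Why: hydroperoxide attacks the exocyclic imide carbonyl selectively (standard Evans auxiliary cleavage) and sulfite reduces the peracid, giving the seco acid without epimerising C2.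

Step 16
Reactants: 24 seco acid
Product: 26 macrolactone (5R,6R,7R,10S,11E,15S,16E)-11-({[tert-butyl(diphenyl)silyl]oxy}methyl)-10-ethyl-2,2,7,15,17-pentamethyl-13-methylidene-6-[(triethylsilyl)oxy]-1,3,9-trioxaspiro[4.13]octadeca-11,16-dien-8-one, via mixed anhydride 25 (not isolated)
Conditions: 2-methyl-6-nitrobenzoic anhydride (1.5 equiv), DMAP (6 equiv), CH2Cl2 (1 mM, 24 added over 12 h), rt
Reagents that add atoms: none
Why: Shiina macrolactonisation, in which the mixed anhydride is intercepted by DMAP and the acylpyridinium is trapped by the C13 hydroxyl at high dilution, closes the 14-membered ring with retention at C13.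

Step 17
Reactants: 26 macrolactone
Product: 27 C3 alcohol (5R,6R,7R,10S,11E,15S,16E)-11-({[tert-butyl(diphenyl)silyl]oxy}methyl)-10-ethyl-6-hydroxy-2,2,7,15,17-pentamethyl-13-methylidene-1,3,9-trioxaspiro[4.13]octadeca-11,16-dien-8-one
Conditions: HF·pyridine, pyridine, THF, 0 °C to rt
Reagents that add atoms: none
Why: buffered fluoride cleaves the triethylsilyl ether much faster than the tert-butyldiphenylsilyl ether and does not touch the acetonide, so only the C3 hydroxyl is freed.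

Step 18
Reactants: 27 C3 alcohol
Product: 28 keto lactone (5R,7R,10S,11E,15S,16E)-11-({[tert-butyl(diphenyl)silyl]oxy}methyl)-10-ethyl-2,2,7,15,17-pentamethyl-13-methylidene-1,3,9-trioxaspiro[4.13]octadeca-11,16-diene-6,8-dione
Conditions: Dess–Martin periodinane (2 equiv), CH2Cl2, 0 °C to rt
Reagents that add atoms: none
Why: Dess–Martin oxidation under non-basic conditions converts the hindered C3 carbinol into the ketone without enolising the new β-keto lactone, so the 2R centre from the aldol is kept.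

Step 19
Reactants: 28 keto lactone
Product: 30 target (3R,5R,7E,9S,12E,14S)-14-ethyl-5-hydroxy-5,13-bis(hydroxymethyl)-3,7,9-trimethyl-11-methylideneoxacyclotetradeca-7,12-diene-2,4-dione, via hydroxymethyl acetonide 29 (not isolated)
Conditions: HF·pyridine (excess), THF, 0 °C to rt; then AcOH/H2O (3:1), 40 °C
Reagents that add atoms: none
Why: fluoride cleaves the allylic silyl ether and mild aqueous acid hydrolyses the dioxolane, and since neither stage is basic the β-keto lactone, the α-ketol and the C2 centre survive.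

## Compound list

1 | 2-methylidenepropane-1,3-diol | C=C(CO)CO | starting material
2 | mono-PMB ether: 2-{[(4-methoxyphenyl)methoxy]methyl}prop-2-en-1-ol | C=C(CO)COCc1ccc(OC)cc1 | intermediate
3 | epoxy alcohol: [(2S)-2-{[(4-methoxyphenyl)methoxy]methyl}oxiran-2-yl]methanol | OC[C@@]1(COCc2ccc(OC)cc2)CO1 | intermediate
4 | alkyne diol: (2R)-2-{[(4-methoxyphenyl)methoxy]methyl}pent-4-yne-1,2-diol | C#CC[C@@](O)(CO)COCc1ccc(OC)cc1 | intermediate
5 | alkyne acetonide: (4S)-4-{[(4-methoxyphenyl)methoxy]methyl}-2,2-dimethyl-4-(prop-2-yn-1-yl)-1,3-dioxolane | C#CC[C@]1(COCc2ccc(OC)cc2)COC(C)(C)O1 | intermediate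
6 | alkenyl(dimethyl)alane: dimethyl[(1E)-3-{(4S)-4-{[(4-methoxyphenyl)methoxy]methyl}-2,2-dimethyl-1,3-dioxolan-4-yl}-2-methylprop-1-en-1-yl]alane | C[Al](C)/C=C(\C)C[C@]1(COCc2ccc(OC)cc2)COC(C)(C)O1 | intermediate
7 | alkenyl iodide: (4S)-4-[(2E)-3-iodo-2-methylprop-2-en-1-yl]-4-{[(4-methoxyphenyl)methoxy]methyl}-2,2-dimethyl-1,3-dioxolane | I/C=C(\C)C[C@]1(COCc2ccc(OC)cc2)COC(C)(C)O1 | intermediate
8 | alkenylboronate: 2-[(1E)-3-{(4S)-4-{[(4-methoxyphenyl)methoxy]methyl}-2,2-dimethyl-1,3-dioxolan-4-yl}-2-methylprop-1-en-1-yl]-4,4,5,5-tetramethyl-1,3,2-dioxaborolane | CC1(C)OB(/C=C(\C)C[C@]2(COCc3ccc(OC)cc3)COC(C)(C)O2)OC1(C)C | intermediate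
9 | (3E)-pent-3-en-2-one | C/C=C/C(C)=O | starting material
10 | methyl ketone: (4S,5E)-7-[(4S)-4-{[(4-methoxyphenyl)methoxy]methyl}-2,2-dimethyl-1,3-dioxolan-4-yl]-4,6-dimethylhept-5-en-2-one | CC(=O)C[C@H](C)/C=C(\C)C[C@]1(COCc2ccc(OC)cc2)COC(C)(C)O1 | intermediate
11 | lithium enolate: lithium (4S,5E)-7-[(4S)-4-{[(4-methoxyphenyl)methoxy]methyl}-2,2-dimethyl-1,3-dioxolan-4-yl]-4,6-dimethylhepta-1,5-dien-2-olate | [Li]OC(=C)C[C@H](C)/C=C(\C)C[C@]1(COCc2ccc(OC)cc2)COC(C)(C)O1 | intermediate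
12 | enol triflate: (4S,5E)-7-[(4S)-4-{[(4-methoxyphenyl)methoxy]methyl}-2,2-dimethyl-1,3-dioxolan-4-yl]-4,6-dimethylhepta-1,5-dien-2-yl trifluoromethanesulfonate | C=C(OS(=O)(=O)C(F)(F)F)C[C@H](C)/C=C(\C)C[C@]1(COCc2ccc(OC)cc2)COC(C)(C)O1 | intermediate
13 | tert-butyl(diphenyl)(prop-2-yn-1-yloxy)silane | C#CCO[Si](c1ccccc1)(c1ccccc1)C(C)(C)C | starting material
14 | enyne PMB ether: (4S)-4-[(2E,4S)-9-{[tert-butyl(diphenyl)silyl]oxy}-2,4-dimethyl-6-methylidenenon-2-en-7-yn-1-yl]-4-{[(4-methoxyphenyl)methoxy]methyl}-2,2-dimethyl-1,3-dioxolane | C=C(C#CCO[Si](c1ccccc1)(c1ccccc1)C(C)(C)C)C[C@H](C)/C=C(\C)C[C@]1(COCc2ccc(OC)cc2)COC(C)(C)O1 | intermediate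
15 | enyne alcohol: {(4S)-4-[(2E,4S)-9-{[tert-butyl(diphenyl)silyl]oxy}-2,4-dimethyl-6-methylidenenon-2-en-7-yn-1-yl]-2,2-dimethyl-1,3-dioxolan-4-yl}methanol | C=C(C#CCO[Si](c1ccccc1)(c1ccccc1)C(C)(C)C)C[C@H](C)/C=C(\C)C[C@]1(CO)COC(C)(C)O1 | intermediate
16 | enyne aldehyde: (4R)-4-[(2E,4S)-9-{[tert-butyl(diphenyl)silyl]oxy}-2,4-dimethyl-6-methylidenenon-2-en-7-yn-1-yl]-2,2-dimethyl-1,3-dioxolane-4-carbaldehyde | C=C(C#CCO[Si](c1ccccc1)(c1ccccc1)C(C)(C)C)C[C@H](C)/C=C(\C)C[C@]1(C=O)COC(C)(C)O1 | intermediate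
17 | (4R)-4-benzyl-3-propanoyl-1,3-oxazolidin-2-one | CCC(=O)N1[C@H](Cc2ccccc2)COC1=O | starting material
18 | dibutylboron Z-enolate of 17: (4R)-4-benzyl-3-[(1Z)-1-[(dibutylboranyl)oxy]prop-1-en-1-yl]-1,3-oxazolidin-2-one | CCCCB(CCCC)O/C(=C\C)N1[C@H](Cc2ccccc2)COC1=O | intermediate
19 | aldol adduct: (4R)-4-benzyl-3-[(2R,3R)-3-{(4R)-4-[(2E,4S)-9-{[tert-butyl(diphenyl)silyl]oxy}-2,4-dimethyl-6-methylidenenon-2-en-7-yn-1-yl]-2,2-dimethyl-1,3-dioxolan-4-yl}-3-hydroxy-2-methylpropanoyl]-1,3-oxazolidin-2-one | C=C(C#CCO[Si](c1ccccc1)(c1ccccc1)C(C)(C)C)C[C@H](C)/C=C(\C)C[C@]1([C@H](O)[C@@H](C)C(=O)N2[C@H](Cc3ccccc3)COC2=O)COC(C)(C)O1 | intermediate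
20 | silyl ether: (4R)-4-benzyl-3-[(2R,3R)-3-{(4R)-4-[(2E,4S)-9-{[tert-butyl(diphenyl)silyl]oxy}-2,4-dimethyl-6-methylidenenon-2-en-7-yn-1-yl]-2,2-dimethyl-1,3-dioxolan-4-yl}-2-methyl-3-[(triethylsilyl)oxy]propanoyl]-1,3-oxazolidin-2-one | C=C(C#CCO[Si](c1ccccc1)(c1ccccc1)C(C)(C)C)C[C@H](C)/C=C(\C)C[C@]1([C@H](O[Si](CC)(CC)CC)[C@@H](C)C(=O)N2[C@H](Cc3ccccc3)COC2=O)COC(C)(C)O1 | intermediate
21 | propanal | CCC=O | starting material
22 | dienyl alcohol: (4R)-4-benzyl-3-[(2R,3R)-3-{(4R)-4-[(2E,4S,7E,9S)-8-({[tert-butyl(diphenyl)silyl]oxy}methyl)-9-hydroxy-2,4-dimethyl-6-methylideneundeca-2,7-dien-1-yl]-2,2-dimethyl-1,3-dioxolan-4-yl}-2-methyl-3-[(triethylsilyl)oxy]propanoyl]-1,3-oxazolidin-2-one | C=C(/C=C(\CO[Si](c1ccccc1)(c1ccccc1)C(C)(C)C)[C@@H](O)CC)C[C@H](C)/C=C(\C)C[C@]1([C@H](O[Si](CC)(CC)CC)[C@@H](C)C(=O)N2[C@H](Cc3ccccc3)COC2=O)COC(C)(C)O1 | intermediate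
23 | lithium peroxycarboxylate: lithium salt of the peroxy acid corresponding to 24 | C=C(/C=C(\CO[Si](c1ccccc1)(c1ccccc1)C(C)(C)C)[C@@H](O)CC)C[C@H](C)/C=C(\C)C[C@]1([C@H](O[Si](CC)(CC)CC)[C@@H](C)C(=O)OO[Li])COC(C)(C)O1 | intermediate
24 | seco acid: (2R,3R)-3-{(4R)-4-[(2E,4S,7E,9S)-8-({[tert-butyl(diphenyl)silyl]oxy}methyl)-9-hydroxy-2,4-dimethyl-6-methylideneundeca-2,7-dien-1-yl]-2,2-dimethyl-1,3-dioxolan-4-yl}-2-methyl-3-[(triethylsilyl)oxy]propanoic acid | C=C(/C=C(\CO[Si](c1ccccc1)(c1ccccc1)C(C)(C)C)[C@@H](O)CC)C[C@H](C)/C=C(\C)C[C@]1([C@H](O[Si](CC)(CC)CC)[C@@H](C)C(=O)O)COC(C)(C)O1 | intermediate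
25 | mixed anhydride of 24 with 2-methyl-6-nitrobenzoic acid | C=C(/C=C(\CO[Si](c1ccccc1)(c1ccccc1)C(C)(C)C)[C@@H](O)CC)C[C@H](C)/C=C(\C)C[C@]1([C@H](O[Si](CC)(CC)CC)[C@@H](C)C(=O)OC(=O)c2c(C)cccc2[N+](=O)[O-])COC(C)(C)O1 | intermediate
26 | macrolactone (C3 OSiEt3, C4/C4' acetonide, C12' OSiPh2tBu): (5R,6R,7R,10S,11E,15S,16E)-11-({[tert-butyl(diphenyl)silyl]oxy}methyl)-10-ethyl-2,2,7,15,17-pentamethyl-13-methylidene-6-[(triethylsilyl)oxy]-1,3,9-trioxaspiro[4.13]octadeca-11,16-dien-8-one | C=C1/C=C(\CO[Si](c2ccccc2)(c2ccccc2)C(C)(C)C)[C@H](CC)OC(=O)[C@H](C)[C@@H](O[Si](CC)(CC)CC)[C@]2(COC(C)(C)O2)C/C(C)=C/[C@@H](C)C1 | intermediate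
27 | C3 alcohol: (5R,6R,7R,10S,11E,15S,16E)-11-({[tert-butyl(diphenyl)silyl]oxy}methyl)-10-ethyl-6-hydroxy-2,2,7,15,17-pentamethyl-13-methylidene-1,3,9-trioxaspiro[4.13]octadeca-11,16-dien-8-one | C=C1/C=C(\CO[Si](c2ccccc2)(c2ccccc2)C(C)(C)C)[C@H](CC)OC(=O)[C@H](C)[C@@H](O)[C@]2(COC(C)(C)O2)C/C(C)=C/[C@@H](C)C1 | intermediate
28 | keto lactone: (5R,7R,10S,11E,15S,16E)-11-({[tert-butyl(diphenyl)silyl]oxy}methyl)-10-ethyl-2,2,7,15,17-pentamethyl-13-methylidene-1,3,9-trioxaspiro[4.13]octadeca-11,16-diene-6,8-dione | C=C1/C=C(\CO[Si](c2ccccc2)(c2ccccc2)C(C)(C)C)[C@H](CC)OC(=O)[C@H](C)C(=O)[C@]2(COC(C)(C)O2)C/C(C)=C/[C@@H](C)C1 | intermediate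
29 | hydroxymethyl acetonide: (5R,7R,10S,11E,15S,16E)-10-ethyl-11-(hydroxymethyl)-2,2,7,15,17-pentamethyl-13-methylidene-1,3,9-trioxaspiro[4.13]octadeca-11,16-diene-6,8-dione | C=C1/C=C(\CO)[C@H](CC)OC(=O)[C@H](C)C(=O)[C@]2(COC(C)(C)O2)C/C(C)=C/[C@@H](C)C1 | intermediate
30 | (3R,5R,7E,9S,12E,14S)-14-ethyl-5-hydroxy-5,13-bis(hydroxymethyl)-3,7,9-trimethyl-11-methylideneoxacyclotetradeca-7,12-diene-2,4-dione (CNP0104552.3) | C=C1/C=C(\CO)[C@H](CC)OC(=O)[C@H](C)C(=O)[C@](O)(CO)C/C(C)=C/[C@@H](C)C1 | target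

## Step count and risks

Total step count: 19. Longest linear sequence: 19 steps (1 to 30); compounds 9, 13, 17 and 21 are bought.

The three steps most likely to fail:

Step 14 (the proposed nickel coupling; the ligand effect and its sense are untested, and the substrate is advanced). The fallback uses known chemistry, sets out from 20 and comes back to the route at 22. The established achiral system (Ni(cod)2, tricyclopentylphosphine, Et3B, EtOAc) couples 20 with propanal with the same regio- and E-selectivity and gives the C13-epimeric dienyl alcohols F1. Dess–Martin oxidation gives the dienone F2. Corey–Bakshi–Shibata reduction with (R)-2-methyl-CBS-oxazaborolidine and catecholborane at −78 °C, the alkenyl group acting as the large substituent, then gives the 13S alcohol 22.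

Step 7 (a β,β-disubstituted alkenylboronate used as the limiting partner may protodeboronate, and the selectivity on a small acyclic enone may be moderate). The fallback sets out from 7 and comes back at 10. Iodine–magnesium exchange with iPrMgCl·LiCl in THF gives the alkenylmagnesium chloride F3. Its CuBr·SMe2-mediated conjugate addition to (4R)-3-[(2E)-but-2-enoyl]-4-phenyl-1,3-oxazolidin-2-one, which is attacked anti to the phenyl group in the chelated s-cis imide, gives the 8S imide F4. AlMe3 with MeNH(OMe)·HCl converts it into the Weinreb amide F5, and MeMgBr gives ketone 10.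

Step 16 (acylation of a hindered dienylic carbinol in a 14-membered ring closure may be slow and oligomerise). The fallback activates the alcohol instead of the acid; it sets out from 22 and comes back at 26. Compound 22 is oxidised with Dess–Martin periodinane to the dienone F2 described above and reduced with (S)-2-methyl-CBS-oxazaborolidine and catecholborane to the 13R alcohol F6. Auxiliary cleavage with LiOH/H2O2 gives the 13-epi seco acid F7. Mitsunobu macrolactonisation (PPh3, diisopropyl azodicarboxylate, toluene, high dilution) then closes the ring by carboxylate attack at C13 with inversion and gives 26.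

## Further compounds

F1 | step 14 | C13-epimeric dienyl alcohols: (4R)-4-benzyl-3-[(2R,3R)-3-{(4R)-4-[(2E,4S,7E,9RS)-8-({[tert-butyl(diphenyl)silyl]oxy}methyl)-9-hydroxy-2,4-dimethyl-6-methylideneundeca-2,7-dien-1-yl]-2,2-dimethyl-1,3-dioxolan-4-yl}-2-methyl-3-[(triethylsilyl)oxy]propanoyl]-1,3-oxazolidin-2-one | C=C(/C=C(\CO[Si](c1ccccc1)(c1ccccc1)C(C)(C)C)C(O)CC)C[C@H](C)/C=C(\C)C[C@]1([C@H](O[Si](CC)(CC)CC)[C@@H](C)C(=O)N2[C@H](Cc3ccccc3)COC2=O)COC(C)(C)O1
F2 | step 14 | dienone: (4R)-4-benzyl-3-[(2R,3R)-3-{(4R)-4-[(2E,4S,7E)-8-({[tert-butyl(diphenyl)silyl]oxy}methyl)-2,4-dimethyl-6-methylidene-9-oxoundeca-2,7-dien-1-yl]-2,2-dimethyl-1,3-dioxolan-4-yl}-2-methyl-3-[(triethylsilyl)oxy]propanoyl]-1,3-oxazolidin-2-one | C=C(/C=C(\CO[Si](c1ccccc1)(c1ccccc1)C(C)(C)C)C(=O)CC)C[C@H](C)/C=C(\C)C[C@]1([C@H](O[Si](CC)(CC)CC)[C@@H](C)C(=O)N2[C@H](Cc3ccccc3)COC2=O)COC(C)(C)O1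
F3 | step 7 | alkenylmagnesium chloride: chlorido[(1E)-3-{(4S)-4-{[(4-methoxyphenyl)methoxy]methyl}-2,2-dimethyl-1,3-dioxolan-4-yl}-2-methylprop-1-en-1-yl]magnesium | Cl[Mg]/C=C(\C)C[C@]1(COCc2ccc(OC)cc2)COC(C)(C)O1
F4 | step 7 | conjugate adduct: (4R)-3-[(3S,4E)-6-{(4S)-4-{[(4-methoxyphenyl)methoxy]methyl}-2,2-dimethyl-1,3-dioxolan-4-yl}-3,5-dimethylhex-4-enoyl]-4-phenyl-1,3-oxazolidin-2-one | O=C(C[C@H](C)/C=C(\C)C[C@]1(COCc2ccc(OC)cc2)COC(C)(C)O1)N1[C@H](c2ccccc2)COC1=O
F5 | step 7 | Weinreb amide: (3S,4E)-N-methoxy-6-{(4S)-4-{[(4-methoxyphenyl)methoxy]methyl}-2,2-dimethyl-1,3-dioxolan-4-yl}-N,3,5-trimethylhex-4-enamide | CON(C)C(=O)C[C@H](C)/C=C(\C)C[C@]1(COCc2ccc(OC)cc2)COC(C)(C)O1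
F6 | step 16 | 13R alcohol: (4R)-4-benzyl-3-[(2R,3R)-3-{(4R)-4-[(2E,4S,7E,9R)-8-({[tert-butyl(diphenyl)silyl]oxy}methyl)-9-hydroxy-2,4-dimethyl-6-methylideneundeca-2,7-dien-1-yl]-2,2-dimethyl-1,3-dioxolan-4-yl}-2-methyl-3-[(triethylsilyl)oxy]propanoyl]-1,3-oxazolidin-2-one | C=C(/C=C(\CO[Si](c1ccccc1)(c1ccccc1)C(C)(C)C)[C@H](O)CC)C[C@H](C)/C=C(\C)C[C@]1([C@H](O[Si](CC)(CC)CC)[C@@H](C)C(=O)N2[C@H](Cc3ccccc3)COC2=O)COC(C)(C)O1
F7 | step 16 | 13-epi seco acid: (2R,3R)-3-{(4R)-4-[(2E,4S,7E,9R)-8-({[tert-butyl(diphenyl)silyl]oxy}methyl)-9-hydroxy-2,4-dimethyl-6-methylideneundeca-2,7-dien-1-yl]-2,2-dimethyl-1,3-dioxolan-4-yl}-2-methyl-3-[(triethylsilyl)oxy]propanoic acid | C=C(/C=C(\CO[Si](c1ccccc1)(c1ccccc1)C(C)(C)C)[C@H](O)CC)C[C@H](C)/C=C(\C)C[C@]1([C@H](O[Si](CC)(CC)CC)[C@@H](C)C(=O)O)COC(C)(C)O1
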